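**Retrosynthetic overview**
- The target acid comes from its methyl ester by saponification.
- The pyran ring of the chroman is the only ring made. Its O1–C2 bond is closed last, by an enantioconvergent dehydrative cycloetherification of a racemic tertiary dienyl carbinol carrying the free phenol; this sets (R)-C2. The benzene and cyclohexene rings are bought.
- The dienyl carbinol comes from an sp2–sp2 Stille union of an E vinylstannane (aryl half) with an E vinyl iodide (terpenoid half).
- Aryl half: methyl 4-hydroxy-3-iodobenzoate and but-3-en-2-ol give the aryl butanone (Heck), which is ethynylated.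
- Terpenoid half: dihydro-β-ionone gives the terminal alkyne, then methylalumination and iodination.

Assumption: the sense of induction of the new acid catalyst in step 6 cannot be predicted, so the catalyst antipode that gives (R) is used (both antipodes are made the same way) and the configuration is checked by correlation with the known-chemistry fallback.

**Route**

Step 1
Reactants: 1 methyl 4-hydroxy-3-iodobenzoate; 2 but-3-en-2-ol
Product: 3 methyl 4-hydroxy-3-(3-oxobutyl)benzoate
Conditions: Pd(OAc)2 (3 mol%), Bu4NCl, NaHCO3, DMF, 60 °C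
Reagents that add atoms: none
Why: Heck arylation of a secondary allylic alcohol under Jeffery conditions: aryl–Pd adds at the terminal carbon and β-hydride elimination toward the carbinol gives the enol and thus the methyl ketone, while NaHCO3 leaves phenol and ester alone.

Step 2
Reactants: 3 methyl 4-hydroxy-3-(3-oxobutyl)benzoate
Product: 4 methyl 4-hydroxy-3-(3-hydroxy-3-methylpent-4-yn-1-yl)benzoate (racemic)
Conditions: HC≡CMgBr (3.5 equiv), THF, −20 → 0 °C; aq NH4Cl
Reagents that add atoms: ethynylmagnesium bromide, C#C[Mg]Br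
Why: Grignard 1,2-addition (ketone ethynylation): the first equivalent makes the magnesium phenoxide, which also deactivates the para ester, so the acetylide adds only to the ketone; the carbinol centre is left racemic because step 6 erases it.

Step 3
Reactants: 5 dihydro-β-ionone, 4-(2,6,6-trimethylcyclohex-1-en-1-yl)butan-2-one
Product: 7 2-(but-3-yn-1-yl)-1,3,3-trimethylcyclohex-1-ene, via enol phosphate 6 (not isolated)
Conditions: LiN(i-Pr)2 (1.1 equiv), THF, −78 °C; ClP(O)(OEt)2, −78 °C → rt; LiN(i-Pr)2 (2.3 equiv), −78 °C → rt; H2O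
Reagents that add atoms: diethyl chlorophosphate, ClP(=O)(OCC)OCC (its atoms are held only by 6 and leave again before 7)
Why: Negishi one-pot conversion of a methyl ketone into a terminal alkyne: kinetic enolisation on the CH3 side, O-phosphorylation, then E2 elimination of the enol phosphate, the product being parked as the lithium acetylide so that it does not isomerise.

Step 4
Reactants: 7 2-(but-3-yn-1-yl)-1,3,3-trimethylcyclohex-1-ene
Product: 9 2-[(3E)-4-iodo-3-methylbut-3-en-1-yl]-1,3,3-trimethylcyclohex-1-ene, via vinylalane 8 (not isolated)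
Conditions: AlMe3 (2 equiv), Cp2ZrCl2 (25 mol%), CH2Cl2, 0 °C → rt; I2, THF, −30 → 0 °C
Reagents that add atoms: trimethylaluminium, C[Al](C)C; iodine, II
Why: Negishi zirconium-catalysed carboalumination: syn addition of Me–Al across the terminal alkyne puts Me on the internal carbon, and iodinolysis with retention gives the E vinyl iodide; the tetrasubstituted ring alkene is inert.

Step 5
Reactants: 4 methyl 4-hydroxy-3-(3-hydroxy-3-methylpent-4-yn-1-yl)benzoate; 9 2-[(3E)-4-iodo-3-methylbut-3-en-1-yl]-1,3,3-trimethylcyclohex-1-ene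
Product: 11 methyl 4-hydroxy-3-[(4E,6E)-3-hydroxy-3,7-dimethyl-9-(2,6,6-trimethylcyclohex-1-en-1-yl)nona-4,6-dien-1-yl]benzoate, via vinylstannane 10 (not isolated)
Conditions: Bu3SnH (1.05 equiv, slow addition), PdCl2(PPh3)2 (2 mol%), THF, 0 °C; then 9, Pd2(dba)3 (2.5 mol%), AsPh3 (20 mol%), NMP, 40 °C
Reagents that add atoms: tributyltin hydride, CCCC[SnH](CCCC)CCCC (its tin group is held only by 10 and leaves again before 11)
Why: Palladium-catalysed syn hydrostannation places tin on the terminal alkyne carbon away from the bulky tertiary carbinol (E stannane), and Stille cross-coupling proceeds with retention at both sp2 carbons to give the E,E diene under neutral conditions that tolerate phenol, tertiary alcohol and ester.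

Step 6
Reactants: 11 methyl 4-hydroxy-3-[(4E,6E)-3-hydroxy-3,7-dimethyl-9-(2,6,6-trimethylcyclohex-1-en-1-yl)nona-4,6-dien-1-yl]benzoate (racemic)
Product: 12 methyl (2R)-2-methyl-2-[(1E,3E)-4-methyl-6-(2,6,6-trimethylcyclohex-1-en-1-yl)hexa-1,3-dien-1-yl]-3,4-dihydro-2H-chromene-6-carboxylate
Conditions: N-triflylphosphoramide of (R)-3,3′-bis(2,4,6-triisopropylphenyl)-H8-BINOL (5 mol%), 5 Å molecular sieves, toluene, −40 °C; Et3N quench
Reagents that add atoms: none
Why: Proposed new method: enantioconvergent dehydrative cycloetherification (intramolecular SN1-type allylic substitution under chiral-counteranion Brønsted acid catalysis). The acid ionises the tertiary, doubly allylic C–OH of either enantiomer of 11 to one achiral W-shaped pentadienyl cation held as a contact ion pair with the chiral phosphoramidate. The anion hydrogen-bonds the phenol O–H and delivers it to one face of the cationic carbon through a chair-like six-membered transition state, so the O–C2 bond, the pyran ring and the (R) quaternary centre form together. Closure at the other cation termini would need 8- or 10-membered rings; the E,E geometry should survive because trapping is expected to be faster than C–C rotation in the ion pair; the aryl ether product is far less basic than the alcohol and should not re-ionise at −40 °C. The closest known reaction types are chiral phosphoramide-catalysed intramolecular allylic substitution of allylic alcohols by phenols to 2H-chromenes and chiral-acid-catalysed intramolecular hydroalkoxylation; neither has been shown for an aliphatic pentadienyl cation closing to a chroman with a quaternary centre.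

Step 7
Reactants: 12 methyl (2R)-2-methyl-2-[(1E,3E)-4-methyl-6-(2,6,6-trimethylcyclohex-1-en-1-yl)hexa-1,3-dien-1-yl]-3,4-dihydro-2H-chromene-6-carboxylate
Product: 13 (2R)-2-methyl-2-[(1E,3E)-4-methyl-6-(2,6,6-trimethylcyclohex-1-en-1-yl)hexa-1,3-dien-1-yl]-3,4-dihydro-2H-chromene-6-carboxylic acid
Conditions: LiOH·H2O (5 equiv), THF/MeOH/H2O (3:1:1), 45 °C; then 1 M HCl to pH 4–5, 0 °C
Reagents that add atoms: lithium hydroxide, [Li+].[OH-]
Why: Ester saponification (BAc2 hydrolysis): hydroxide attacks only the methyl ester, the quaternary stereocentre has no acidic hydrogen and the tertiary allylic aryl ether is base-stable; the cold, brief acidification avoids ionising that ether.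

**Compound list**
1 | methyl 4-hydroxy-3-iodobenzoate | COC(=O)c1ccc(O)c(I)c1 | starting material
2 | but-3-en-2-ol (racemic) | CC(O)C=C | starting material
3 | methyl 4-hydroxy-3-(3-oxobutyl)benzoate | COC(=O)c1ccc(O)c(CCC(C)=O)c1 | intermediate
4 | methyl 4-hydroxy-3-(3-hydroxy-3-methylpent-4-yn-1-yl)benzoate (racemic) | COC(=O)c1ccc(O)c(CCC(C)(O)C#C)c1 | intermediate
5 | dihydro-β-ionone, 4-(2,6,6-trimethylcyclohex-1-en-1-yl)butan-2-one | CC(=O)CCC1=C(C)CCCC1(C)C | starting material
6 | diethyl 4-(2,6,6-trimethylcyclohex-1-en-1-yl)but-1-en-2-yl phosphate (enol phosphate, not isolated) | C=C(CCC1=C(C)CCCC1(C)C)OP(=O)(OCC)OCC | intermediate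
7 | 2-(but-3-yn-1-yl)-1,3,3-trimethylcyclohex-1-ene | C#CCCC1=C(C)CCCC1(C)C | intermediate
8 | dimethyl[(1E)-2-methyl-4-(2,6,6-trimethylcyclohex-1-en-1-yl)but-1-en-1-yl]alumane (vinylalane, not isolated) | C[Al](C)/C=C(\C)CCC1=C(C)CCCC1(C)C | intermediate
9 | 2-[(3E)-4-iodo-3-methylbut-3-en-1-yl]-1,3,3-trimethylcyclohex-1-ene | I/C=C(\C)CCC1=C(C)CCCC1(C)C | intermediate
10 | methyl 4-hydroxy-3-[(4E)-3-hydroxy-3-methyl-5-(tributylstannyl)pent-4-en-1-yl]benzoate (racemic vinylstannane, not isolated) | COC(=O)c1ccc(O)c(CCC(C)(O)/C=C/[Sn](CCCC)(CCCC)CCCC)c1 | intermediate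
11 | methyl 4-hydroxy-3-[(4E,6E)-3-hydroxy-3,7-dimethyl-9-(2,6,6-trimethylcyclohex-1-en-1-yl)nona-4,6-dien-1-yl]benzoate (racemic) | COC(=O)c1ccc(O)c(CCC(C)(O)/C=C/C=C(\C)CCC2=C(C)CCCC2(C)C)c1 | intermediate
12 | methyl (2R)-2-methyl-2-[(1E,3E)-4-methyl-6-(2,6,6-trimethylcyclohex-1-en-1-yl)hexa-1,3-dien-1-yl]-3,4-dihydro-2H-chromene-6-carboxylate | CC1=C(CC/C(C)=C/C=C/[C@@]2(C)CCc3cc(C(=O)OC)ccc3O2)C(C)(C)CCC1 | intermediate
13 | (2R)-2-methyl-2-[(1E,3E)-4-methyl-6-(2,6,6-trimethylcyclohex-1-en-1-yl)hexa-1,3-dien-1-yl]-3,4-dihydro-2H-chromene-6-carboxylic acid | CC1=C(CC/C(C)=C/C=C/[C@@]2(C)CCc3cc(C(=O)O)ccc3O2)C(C)(C)CCC1 | target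

**Totals**
Total step count: 7. Longest linear sequence: 5 (steps 1, 2, 5, 6, 7; the branch through steps 3, 4, 5, 6, 7 is equally long).

**Three steps most likely to fail**

Step 6 (the proposed new step). The risks are E1 loss of a proton from the pentadienyl cation to tetraenes, racemic background closure of the very labile carbinol, and low or unpredictable enantioselectivity. The fallback uses known chemistry, sets out from 3 and comes back at 12. Wittig olefination of 3 with ethylidenetriphenylphosphorane (EtPPh3Br, KOt-Bu, 2.2 equiv, THF) gives the alkenyl phenol methyl 4-hydroxy-3-(3-methylpent-3-en-1-yl)benzoate F1 as an E/Z mixture. Enantioselective Wacker-type oxidative cyclization (Pd(O2CCF3)2 10 mol%, the Bn-BOXAX antipode that gives R, p-benzoquinone, MeOH, 60 °C; oxypalladation by divalent palladium, then β-hydride elimination) gives methyl (2R)-2-ethenyl-2-methyl-3,4-dihydro-2H-chromene-6-carboxylate F2. Heck alkenylation of F2 with vinyl iodide 9 (Pd(OAc)2, Ag2CO3, DMF, 50 °C) then gives 12; the quaternary allylic carbon leaves only terminal attack and no allylic hydrogen, so the E,E diene results.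

Step 5 (one-pot hydrostannation and Stille coupling). The risks are regioisomeric stannane, protodestannylation by the free phenol, reduction of 9 by residual hydride, and premature acid-induced closure of 11 (purify on Et3N-deactivated silica, use at once). The fallback sets out from 4 and 9 and comes back at 11. Sonogashira coupling (PdCl2(PPh3)2, CuI, Et3N, THF, rt) gives the enynol methyl 4-hydroxy-3-[(6E)-3-hydroxy-3,7-dimethyl-9-(2,6,6-trimethylcyclohex-1-en-1-yl)non-6-en-4-yn-1-yl]benzoate F3. Ruthenium-catalysed trans-hydrosilylation ([Cp*Ru(MeCN)3]PF6, (EtO)3SiH, CH2Cl2, 0 °C) gives the alkenylsilane methyl 4-hydroxy-3-[(4Z,6E)-3-hydroxy-3,7-dimethyl-5-(triethoxysilyl)-9-(2,6,6-trimethylcyclohex-1-en-1-yl)nona-4,6-dien-1-yl]benzoate F4 (the regioisomeric silane would give the same product). Protodesilylation (AgF, THF/MeOH/H2O, rt) gives 11 with the E,E diene.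

Step 1 (Heck reaction of the free ortho-iodophenol with the allylic alcohol). The risks are β-hydride elimination toward the aryl side and closure of 3 to its hemiketal with dehydration to a 4H-chromene. The fallback sets out from 1 and comes back at 3. A conventional Heck reaction with but-3-en-2-one (Pd(OAc)2, Et3N, MeCN, 80 °C) gives the enone methyl 4-hydroxy-3-[(1E)-3-oxobut-1-en-1-yl]benzoate F5, and hydrogenation of its C=C bond (H2 1 atm, Pd/C (palladium on carbon), EtOAc, rt) gives 3.

**Further compounds**
F1 | step 6 | methyl 4-hydroxy-3-(3-methylpent-3-en-1-yl)benzoate (E/Z mixture) | COC(=O)c1ccc(O)c(CCC(C)=CC)c1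
F2 | step 6 | methyl (2R)-2-ethenyl-2-methyl-3,4-dihydro-2H-chromene-6-carboxylate | C=C[C@@]1(C)CCc2cc(C(=O)OC)ccc2O1
F3 | step 5 | methyl 4-hydroxy-3-[(6E)-3-hydroxy-3,7-dimethyl-9-(2,6,6-trimethylcyclohex-1-en-1-yl)non-6-en-4-yn-1-yl]benzoate (racemic) | COC(=O)c1ccc(O)c(CCC(C)(O)C#C/C=C(\C)CCC2=C(C)CCCC2(C)C)c1
F4 | step 5 | methyl 4-hydroxy-3-[(4Z,6E)-3-hydroxy-3,7-dimethyl-5-(triethoxysilyl)-9-(2,6,6-trimethylcyclohex-1-en-1-yl)nona-4,6-dien-1-yl]benzoate (racemic) | COC(=O)c1ccc(O)c(CCC(C)(O)/C=C(\[Si](OCC)(OCC)OCC)/C=C(\C)CCC2=C(C)CCCC2(C)C)c1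
F5 | step 1 | methyl 4-hydroxy-3-[(1E)-3-oxobut-1-en-1-yl]benzoate | COC(=O)c1ccc(O)c(/C=C/C(C)=O)c1
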